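## The problem

The target 19 is a diaryl ether between two different benzene rings. Ring A is a methyl benzoate (C1) with oxygen on both ortho carbons, a prenyl ether at C2 and the aryl ether at C6, and a methyl group at C4; ring B carries the ether oxygen at C1', a hydroxymethyl group at C2' and methoxy groups at C4' and C6'. The ether oxygen sits between three ortho substituents (the ester on ring A, CH2OH and OMe on ring B) and the ring B phenol is electron-rich and hindered, so a late copper-mediated or SNAr union of two finished arenes is the least attractive bond to make. The second difficulty is that the two ortho oxygens of ring A are equivalent in any symmetrical 2,6-dihydroxy precursor and must be told apart, one to carry the aryl group and one the prenyl group. There is no stereocentre and no stereogenic alkene (the prenyl terminus bears two methyl groups), so a stereocentre that appears in an intermediate may stay racemic if it is destroyed later. The fragile groups are the aryl prenyl ether (acid, heat, quinone oxidants), the benzylic alcohol on the electron-rich ring B (oxidation, ionisation, and as its alkoxide attack on the ring A ester to give an eight-membered lactone) and the methyl ester. The feature that opens the route is the array C6(OAr)–C1(CO2Me)–C2(O) of ring A: it is the dehydro form of a 2-methoxycarbonyl-5-methylcyclohexane-1,3-dione in which the C6 oxygen is an enol aryl ether and the C2 oxygen a ketone. In that form C6 and C1 are the β- and α-carbons of an alkynoate and C2 is an ester carbonyl at the end of the tether C5–C4(Me)–C3, so the aryl–oxygen bond and ring A can both be made from an open-chain ynoate diester.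

## Retrosynthesis

**19 back to 16 and 17.** The last two cuts are the O–Si bond of silyl ether 18 and the O–CH2 bond of the prenyl ether, which lead to salicylate 16 and prenyl bromide 17. The prenyl group is placed after ring A has been aromatised, because an allylic aryl ether would not survive a quinone oxidant and because the oxygen that carries it is still a ketone before that point. The silyl ether is kept to the very end, so that the benzylic alcohol is never free during the oxidation or under carbonate base. The forward steps ask only for O-alkylation of a hydrogen-bonded phenol and for a buffered fluoride cleavage.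

**16 back to 15.** Two C–H bonds of ring A are restored, which gives cyclohexenone 15. The neighbouring choice, cutting the O–C6 bond on the arene itself, would need a hindered copper coupling and a ring A partner whose two oxygens had already been differentiated. At the cyclohexenone level the C6 oxygen is a vinylogous carbonate and the C2 oxygen is a ketone, so the two are different by construction. The price is one dehydrogenation and a racemic methyl-bearing carbon that becomes sp2 in the same step.

**15 back to 12 and 8 (key disconnection).** The O–C6 and C1–C2 bonds of ring A are cut together, which gives phenol 12 and the acyclic ynoate diester 8.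
- Cutting O–C6 alone would mean addition–elimination on a preformed chloro-enone ring; this is known chemistry and is kept as the fallback.
- Cutting C1–C2 alone would require a vinyl anion to be made from a C–H bond.
- The double cut asks the phenoxide of 12 to add to an unhindered sp carbon of 8 and the resulting carbanion to acylate itself on the tethered ester.
- The spectator on 12 is a silyl ether: an aldehyde at that position would intercept the carbanion in a chromene-type closure, and a free alcohol would compete as a nucleophile.
- The tether of 8 is left saturated. An enyne would give the arene directly, but it would need a Z alkene and would invite addition at the remote alkene carbon.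

**8 back to 1 and 5.** The Csp–CO2Me bond of 8 is cut to terminal alkyne 7. This bond is made by oxidative methoxycarbonylation, because deprotonation of the alkyne and trapping with a chloroformate cannot be used beside an enolisable ester. The triple bond of 7 is cut to aldehyde 4 and the one-carbon diazophosphonate 5; this homologation runs under carbonate base and tolerates the ester. Aldehyde 4 comes from alcohol 3 and acid 2, and 2 comes from the symmetrical anhydride 1. Opening 1 with methanol differentiates the two chain ends in the first step and places the methyl branch where C4 of ring A will be.

**12 back to 9.** The O–Si bond of 12 is cut to diol 11, the benzylic C–O bond is taken back to aldehyde 10, and the C5 methoxy group of 10 is taken back to the bromide of commercial 9. Compound 9 already holds the 1,2,3,5 pattern of ring B, so the only arene functionalisation needed is a C–Br to C–OMe exchange. The forward sequence asks for one site-selective step: silylation of the primary alcohol of 11 in the presence of the hindered phenol.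

## Roads not taken

**Alternative 1:** Ring A is cut at C1–C2 and C3–C4. The forward key step is an inverse-demand Diels–Alder reaction of the aryloxy pyrone ester A2 with the ketene acetal A3; loss of the lactone bridge and of one alkoxy group gives the arene A1.
- Merits: ring A is formed at the aromatic oxidation level. The polarisation of both partners fixes the regiochemistry. Cycloadditions of 3-alkoxycarbonyl-2-pyrones with ketene acetals are an established reaction type, which the cascade of the chosen plan is not.
- Weak points: the C2 oxygen arrives as a methyl ether. It must be cleaved selectively beside the ester methyl and the two ring B methoxy groups and then replaced by prenyl, and the ring B aldehyde must be reduced afterwards. The aryloxy group at C4 of A2 weakens the electron demand of the pyrone and is itself a leaving group on a vinylogous carbonate. A2 has to be built in several steps by carboxylation, activation and aryloxylation of a hydroxypyrone.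
- Comparison: three steps follow A1, the same number as follow 15. Alternative 1 is ahead in precedent for its key step. The chosen plan sets against this that its second ring A oxygen emerges as a ketone that becomes the free phenol directly, with no selective demethylation, and that its two precursors come from cheap materials by routine steps.

**Alternative 2:** Ring B is cut at C1'–C2'. The forward key step is a base-mediated aldol closure of the aryloxy trione A5, in which the aryloxymethylene carbon adds to the ketone next to the acetal carbon; dehydration and enolisation give the resorcinol A4.
- Merits: the ether oxygen is attached by alkylation of a ring A phenol at an sp3 carbon, so no hindered arylation is needed. The prenyl ether is in place from the start. The closure follows a known polyketide-type pattern.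
- Weak points: the most acidic positions of A5 are the two methylenes between the carbonyl groups, not the aryloxymethylene carbon that must react. Pyranone formation from the tricarbonyl array competes. The aryloxymethylene carbanion can also attack the neighbouring ring A ester in a five-membered closure. Assembly of A5 needs polyanion chemistry beside that ester. The ring A phenol it starts from still requires statistical mono-prenylation of a symmetrical diol. After A4, double O-methylation, acetal hydrolysis and reduction are needed.
- Comparison: Alternative 2 avoids the crowded aryl–oxygen bond as completely as the chosen plan does. It is longer and has more competing closures. The chosen plan takes ring B with its substitution pattern from a commercial arene.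

**Alternative 3:** Ring A is cut at O–C6 and C1–CO2Me. In the forward key step fluoride releases the aryne from silyl triflate A7; the ring B phenoxide derived from the aryl methyl carbonate A8 adds at C6, and the aryl anion at C1 takes the methoxycarbonyl group from the carbonate to give A6.
- Merits: this is the most convergent plan. Both rings are aromatic throughout. The innate preference of a 3-alkoxyaryne places the anion next to the prenyloxy group, which is where the ester is needed. Only a carbonate methanolysis follows A6. If the key step worked, this route would be shorter than the chosen one.
- Weak points: the acyl transfer to the aryl anion is intermolecular or must pass through a strained transition state. Protonation, or addition to a second aryne, then gives the ester-free diaryl ether, the usual result of phenoxide–aryne additions. The benzylic carbonate of A8 is a second acyl donor and a leaving group on an electron-rich ring. The prenyl alkene lies close to the aryne. A7 needs mono-prenylation of a symmetrical resorcinol and an ortho-silylation sequence.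
- Comparison: the chosen plan gives up the shorter endgame. In return its carbanion is acylated intramolecularly through a six-membered closure, its precursors 8 and 12 are made by routine steps, and its key intermediate 15 can also be reached by known chemistry.

Key step: step 9

Remark: the target has no stereocentre; every intermediate with the methyl-bearing sp3 carbon is carried as the racemate, and the in-flask species 13 and 14 are written as potassium salts.

## Route

Step 1
Reactants: 1 3-methylglutaric anhydride
Product: 2 racemic 5-methoxy-3-methyl-5-oxopentanoic acid
Conditions: MeOH, reflux
Reagents that add atoms: methanol, CO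
Why: Alcoholysis of a cyclic anhydride; the two carbonyl groups of the meso anhydride are enantiotopic, so a single racemic half-ester should result.

Step 2
Reactants: 2 racemic 5-methoxy-3-methyl-5-oxopentanoic acid
Product: 3 racemic methyl 5-hydroxy-3-methylpentanoate
Conditions: BH3·SMe2, THF, 0 °C → rt; aqueous work-up
Reagents that add atoms: none
Why: Chemoselective borane reduction of a carboxylic acid beside an ester (via the acyloxyborane); the product is used without storage to avoid lactonisation.

Step 3
Reactants: 3 racemic methyl 5-hydroxy-3-methylpentanoate
Product: 4 racemic methyl 3-methyl-5-oxopentanoate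
Conditions: TEMPO (cat.), PhI(OAc)2, CH2Cl2, rt
Reagents that add atoms: none
Why: Oxoammonium-mediated oxidation of a primary alcohol, which stops at the aldehyde under anhydrous conditions and leaves the ester untouched.

Step 4
Reactants: 4 racemic methyl 3-methyl-5-oxopentanoate; 5 dimethyl (1-diazo-2-oxopropyl)phosphonate
Product: 7 racemic methyl 3-methylhex-5-ynoate, via dimethyl (diazomethyl)phosphonate 6 (not isolated)
Conditions: K2CO3, MeOH, 0 °C → rt
Reagents that add atoms: none
Why: Ohira–Bestmann modification of the Seyferth–Gilbert homologation: methanolysis of 5 gives 6, whose anion adds to the aldehyde; loss of dimethyl phosphate and N2 and a 1,2-hydride shift in the alkylidene carbene give the terminal alkyne; the methyl ester is inert in methanol.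

Step 5
Reactants: 7 racemic methyl 3-methylhex-5-ynoate
Product: 8 racemic dimethyl 5-methylhept-2-ynedioate
Conditions: PdCl2 (cat.), CuCl2, NaOAc, CO (1 atm), MeOH, rt
Reagents that add atoms: carbon monoxide, [C-]#[O+]; methanol, CO
Why: Oxidative alkoxycarbonylation of a terminal alkyne (Tsuji conditions): the alkynyl complex of divalent palladium inserts CO and is cleaved by methanol, and CuCl2 returns zerovalent palladium to the divalent state; no strong base is involved, so the saturated ester is not enolised.

Step 6
Reactants: 9 5-bromo-2-hydroxy-3-methoxybenzaldehyde
Product: 10 2-hydroxy-3,5-dimethoxybenzaldehyde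
Conditions: NaOMe, CuBr (cat.), DMF–MeOH, 100 °C; aq. HCl work-up
Reagents that add atoms: sodium methoxide, [Na+].[O-]C
Why: Copper-catalysed Ullmann-type methoxylation of an aryl bromide, the same reaction type that converts 5-bromovanillin into syringaldehyde; the aldehyde is shielded as the salicylaldehyde phenoxide during the reaction.

Step 7
Reactants: 10 2-hydroxy-3,5-dimethoxybenzaldehyde
Product: 11 2-(hydroxymethyl)-4,6-dimethoxyphenol
Conditions: NaBH4, MeOH, 0 °C
Reagents that add atoms: none
Why: Borohydride reduction of an aryl aldehyde to the benzylic alcohol; neutral work-up avoids ionisation of the electron-rich salicyl alcohol.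

Step 8
Reactants: 11 2-(hydroxymethyl)-4,6-dimethoxyphenol
Product: 12 2-(tert-butyldimethylsilyloxymethyl)-4,6-dimethoxyphenol
Conditions: TBSCl (1.05 equiv), imidazole, CH2Cl2, 0 °C
Reagents that add atoms: tert-butyldimethylsilyl chloride, C[Si](C)(Cl)C(C)(C)C
Why: Site-selective silylation: the primary benzylic alcohol should react faster than the phenol, which is flanked by two ortho substituents and hydrogen-bonded, as in the known mono-silylation of salicyl alcohols.

Step 9
Reactants: 12 2-(tert-butyldimethylsilyloxymethyl)-4,6-dimethoxyphenol; 8 racemic dimethyl 5-methylhept-2-ynedioate
Product: 15 racemic methyl 2-[2-(tert-butyldimethylsilyloxymethyl)-4,6-dimethoxyphenoxy]-4-methyl-6-oxocyclohex-1-ene-1-carboxylate, via potassium phenoxide 13 (not isolated), via potassium allenolate 14 (not isolated)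
Conditions: KH, THF, 0 °C; then 8, 18-crown-6, −40 °C → rt; AcOH quench
Reagents that add atoms: none
Why: Proposed new method: KH turns 12 into phenoxide 13 and leaves no proton donor behind; 13 should add anti to the β-carbon C3 of ynoate 8 (chain numbering of 8), the closest known reaction type being the base-mediated oxa-Michael addition of phenols to alkynoates. The adduct 14 carries its carbanion at C2 on the same side of the new double bond as the C4–C7 tether (as an allenolate it is linear at C2 and can reach that geometry in any case) and should attack the C7 ester carbonyl in a 6-exo-trig Dieckmann closure in which the C2=C3 bond lies inside the new ring, as in the known conjugate addition–Dieckmann cyclisation of organocuprates with acetylenic diesters. Loss of methoxide gives 15, and the methoxide should be consumed by deprotonating 15 at its γ-methylene to an extended dienolate, which shields the vinylogous carbonate carbon from aryloxide–methoxide exchange until the acetic acid quench. No stereocentre is created; the methyl-bearing carbon stays racemic and is erased in step 10. The step needs C-acylation at C2 to outrun both protonation of 14 and the rival Dieckmann closure of a C6 ester enolate onto the C1 ester; the absence of free phenol or alcohol, the cis placement of carbanion and tether, and the fact that neither phenoxide nor the released methoxide can form the saturated ester enolate in quantity should secure this. Should 13 first isomerise 8 to its allenoate, addition at the same carbon would give a dienolate that acylates at the same C2, so both channels converge on 15.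

Step 10
Reactants: 15 racemic methyl 2-[2-(tert-butyldimethylsilyloxymethyl)-4,6-dimethoxyphenoxy]-4-methyl-6-oxocyclohex-1-ene-1-carboxylate
Product: 16 methyl 2-[2-(tert-butyldimethylsilyloxymethyl)-4,6-dimethoxyphenoxy]-6-hydroxy-4-methylbenzoate
Conditions: DDQ, 1,4-dioxane, 80 °C
Reagents that add atoms: none
Why: Quinone dehydrogenation of a cyclohexenone to the phenol, the known conversion of 2-acylcyclohexane-1,3-dione derivatives into resorcylates: hydride abstraction from the dienol and tautomerisation give the hydrogen-bonded salicylate, and the methyl-bearing stereocentre becomes sp2.

Step 11
Reactants: 16 methyl 2-[2-(tert-butyldimethylsilyloxymethyl)-4,6-dimethoxyphenoxy]-6-hydroxy-4-methylbenzoate; 17 prenyl bromide (1-bromo-3-methylbut-2-ene)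
Product: 18 methyl 2-[2-(tert-butyldimethylsilyloxymethyl)-4,6-dimethoxyphenoxy]-4-methyl-6-(3-methylbut-2-enyloxy)benzoate
Conditions: K2CO3, DMF, 40 °C
Reagents that add atoms: none
Why: Williamson O-alkylation of the salicylate phenoxide by SN2 at the primary allylic bromide; the silyl ether and the ester are stable to carbonate in DMF.

Step 12
Reactants: 18 methyl 2-[2-(tert-butyldimethylsilyloxymethyl)-4,6-dimethoxyphenoxy]-4-methyl-6-(3-methylbut-2-enyloxy)benzoate
Product: 19 methyl 2-[2-(hydroxymethyl)-4,6-dimethoxyphenoxy]-4-methyl-6-(3-methylbut-2-enyloxy)benzoate (CNP0573678.0)
Conditions: Bu4NF, AcOH, THF, 0 °C → rt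
Reagents that add atoms: none
Why: Fluoride cleavage of a primary silyl ether; the acetic acid buffer keeps the benzylic oxygen protonated so that it cannot attack the ring A ester, and the prenyl ether is untouched.

## Compound list

1 | 3-methylglutaric anhydride | CC1CC(=O)OC(=O)C1 | starting material
2 | racemic 5-methoxy-3-methyl-5-oxopentanoic acid | COC(=O)CC(C)CC(=O)O | intermediate
3 | racemic methyl 5-hydroxy-3-methylpentanoate | COC(=O)CC(C)CCO | intermediate
4 | racemic methyl 3-methyl-5-oxopentanoate | COC(=O)CC(C)CC=O | intermediate
5 | dimethyl (1-diazo-2-oxopropyl)phosphonate | COP(=O)(OC)C(=[N+]=[N-])C(C)=O | starting material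
6 | dimethyl (diazomethyl)phosphonate | COP(=O)(OC)C=[N+]=[N-] | intermediate (not isolated)
7 | racemic methyl 3-methylhex-5-ynoate | COC(=O)CC(C)CC#C | intermediate
8 | racemic dimethyl 5-methylhept-2-ynedioate | COC(=O)C#CCC(C)CC(=O)OC | intermediate
9 | 5-bromo-2-hydroxy-3-methoxybenzaldehyde | COc1cc(Br)cc(C=O)c1O | starting material
10 | 2-hydroxy-3,5-dimethoxybenzaldehyde | COc1cc(C=O)c(O)c(OC)c1 | intermediate
11 | 2-(hydroxymethyl)-4,6-dimethoxyphenol | COc1cc(CO)c(O)c(OC)c1 | intermediate
12 | 2-(tert-butyldimethylsilyloxymethyl)-4,6-dimethoxyphenol | COc1cc(CO[Si](C)(C)C(C)(C)C)c(O)c(OC)c1 | intermediate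
13 | potassium 2-(tert-butyldimethylsilyloxymethyl)-4,6-dimethoxyphenoxide | COc1cc(CO[Si](C)(C)C(C)(C)C)c([O-])c(OC)c1.[K+] | intermediate (not isolated)
14 | potassium allenolate of dimethyl 3-[2-(tert-butyldimethylsilyloxymethyl)-4,6-dimethoxyphenoxy]-5-methylhept-2-enedioate (carbanion at C2; racemic, allene axis not controlled) | COC(=O)CC(C)CC(Oc1c(CO[Si](C)(C)C(C)(C)C)cc(OC)cc1OC)=C=C([O-])OC.[K+] | intermediate (not isolated)
15 | racemic methyl 2-[2-(tert-butyldimethylsilyloxymethyl)-4,6-dimethoxyphenoxy]-4-methyl-6-oxocyclohex-1-ene-1-carboxylate | COC(=O)C1=C(Oc2c(CO[Si](C)(C)C(C)(C)C)cc(OC)cc2OC)CC(C)CC1=O | intermediate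
16 | methyl 2-[2-(tert-butyldimethylsilyloxymethyl)-4,6-dimethoxyphenoxy]-6-hydroxy-4-methylbenzoate | COC(=O)c1c(O)cc(C)cc1Oc1c(CO[Si](C)(C)C(C)(C)C)cc(OC)cc1OC | intermediate
17 | prenyl bromide (1-bromo-3-methylbut-2-ene) | CC(C)=CCBr | starting material
18 | methyl 2-[2-(tert-butyldimethylsilyloxymethyl)-4,6-dimethoxyphenoxy]-4-methyl-6-(3-methylbut-2-enyloxy)benzoate | COC(=O)c1c(OCC=C(C)C)cc(C)cc1Oc1c(CO[Si](C)(C)C(C)(C)C)cc(OC)cc1OC | intermediate
19 | methyl 2-[2-(hydroxymethyl)-4,6-dimethoxyphenoxy]-4-methyl-6-(3-methylbut-2-enyloxy)benzoate | COC(=O)c1c(OCC=C(C)C)cc(C)cc1Oc1c(CO)cc(OC)cc1OC | target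

## Step count and risks

Total step count: 12. Longest linear sequence: 9 steps (steps 1–5 and 9–12, from 1 to 19); the ring B branch (steps 6–8) joins at step 9.

**Step 9 (key step, proposed new method).**
- What may go wrong: the carbanion of 14 may be protonated before it closes the ring, for instance by a propargylic or α-ester C–H of a second molecule of 8, so that the reaction stops at the open-chain aryloxy enoate. If stronger base is then used, ring closure may occur in the wrong sense from the saturated ester enolate. Methoxide may also exchange with the aryloxide at the vinylogous carbonate carbon.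
- Fallback (known chemistry): it sets out from acid 2 and phenol 12 and comes back at 15. Acid 2 would be activated with carbonyldiimidazole to methyl 5-(imidazol-1-yl)-3-methyl-5-oxopentanoate F1. F1 would be extended with Mg(O2CCH2CO2Me)2, with decarboxylation, to dimethyl 5-methyl-3-oxoheptanedioate F2. F2 would be closed with NaOMe in MeOH, a Dieckmann-type acylation of the doubly activated methylene, to methyl 2-hydroxy-4-methyl-6-oxocyclohex-1-ene-1-carboxylate F3. Oxalyl chloride with catalytic DMF would convert F3 into methyl 2-chloro-4-methyl-6-oxocyclohex-1-ene-1-carboxylate F4. Addition–elimination of 12 on F4 (K2CO3, MeCN, through 13) would give 15. From 2 this detour costs four steps against the five of steps 2–5 and 9, so it does not lengthen the route; it would be used only if the cascade fails, since the proposal rests on that disconnection.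

**Step 10.**
- What may go wrong: the quinone may oxidise the electron-rich ring B or its benzylic silyl ether, or hydride abstraction may be slow because the vinylogous carbonate enolises reluctantly.
- Fallback: it sets out from 15 and comes back at 16. Deprotonation with LiN(SiMe3)2 in THF at −78 °C and selenenylation with PhSeBr, anti to the neighbouring methyl group, would give methyl 2-[2-(tert-butyldimethylsilyloxymethyl)-4,6-dimethoxyphenoxy]-4-methyl-6-oxo-5-(phenylselanyl)cyclohex-1-ene-1-carboxylate F5. Oxidation with H2O2 and pyridine in CH2Cl2 would give the selenoxide F6 (the 5-benzeneseleninyl analogue of F5). Its syn elimination toward the C4 hydrogen and tautomerisation of the dienone would give 16.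

**Step 8.**
- What may go wrong: loss of site selectivity, with silylation of the phenol or of both hydroxyl groups.
- Fallback: it sets out from 11 and comes back at 12. Exhaustive silylation (excess TBSCl, imidazole, DMF) would give tert-butyl{[2-(tert-butyldimethylsilyloxy)-3,5-dimethoxyphenyl]methoxy}dimethylsilane F7. Selective methanolysis of the aryl silyl ether (K2CO3, MeOH) would then free the phenol only.

**Step 2.**
- What may go wrong: cyclisation of the δ-hydroxy ester to the six-membered lactone with loss of methanol during work-up or concentration, or partial reduction of the ester.
- Fallback: it sets out from 2 and comes back at 4, bypassing 3. Coupling of 2 with ethanethiol (dicyclohexylcarbodiimide, catalytic DMAP) would give methyl 5-(ethylsulfanyl)-3-methyl-5-oxopentanoate F8. Fukuyama reduction (Et3SiH, Pd/C, acetone) would give aldehyde 4 directly.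

## Further compounds

F1 | step 9 | racemic methyl 5-(1H-imidazol-1-yl)-3-methyl-5-oxopentanoate | COC(=O)CC(C)CC(=O)n1ccnc1
F2 | step 9 | racemic dimethyl 5-methyl-3-oxoheptanedioate | COC(=O)CC(=O)CC(C)CC(=O)OC
F3 | step 9 | racemic methyl 2-hydroxy-4-methyl-6-oxocyclohex-1-ene-1-carboxylate (enol form of 2-methoxycarbonyl-5-methylcyclohexane-1,3-dione) | COC(=O)C1=C(O)CC(C)CC1=O
F4 | step 9 | racemic methyl 2-chloro-4-methyl-6-oxocyclohex-1-ene-1-carboxylate | COC(=O)C1=C(Cl)CC(C)CC1=O
F5 | step 10 | racemic methyl 2-[2-(tert-butyldimethylsilyloxymethyl)-4,6-dimethoxyphenoxy]-4-methyl-6-oxo-5-(phenylselanyl)cyclohex-1-ene-1-carboxylate, 4,5-trans expected (one enantiomer drawn) | COC(=O)C1=C(Oc2c(CO[Si](C)(C)C(C)(C)C)cc(OC)cc2OC)C[C@H](C)[C@@H]([Se]c2ccccc2)C1=O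
F6 | step 10 | racemic methyl 5-(benzeneseleninyl)-2-[2-(tert-butyldimethylsilyloxymethyl)-4,6-dimethoxyphenoxy]-4-methyl-6-oxocyclohex-1-ene-1-carboxylate, 4,5-trans, mixture at selenium (one enantiomer drawn) | COC(=O)C1=C(Oc2c(CO[Si](C)(C)C(C)(C)C)cc(OC)cc2OC)C[C@H](C)[C@@H]([Se](=O)c2ccccc2)C1=O
F7 | step 8 | tert-butyl{[2-(tert-butyldimethylsilyloxy)-3,5-dimethoxyphenyl]methoxy}dimethylsilane | COc1cc(CO[Si](C)(C)C(C)(C)C)c(O[Si](C)(C)C(C)(C)C)c(OC)c1
F8 | step 2 | racemic methyl 5-(ethylsulfanyl)-3-methyl-5-oxopentanoate | CCSC(=O)CC(C)CC(=O)OC
A1 | alternative 1 | methyl 2-(2-formyl-4,6-dimethoxyphenoxy)-6-methoxy-4-methylbenzoate | COC(=O)c1c(OC)cc(C)cc1Oc1c(C=O)cc(OC)cc1OC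
A2 | alternative 1 | methyl 4-(2-formyl-4,6-dimethoxyphenoxy)-6-methyl-2-oxo-2H-pyran-3-carboxylate | COC(=O)C1=C(Oc2c(C=O)cc(OC)cc2OC)C=C(C)OC1=O
A3 | alternative 1 | 1,1-dimethoxyethene | C=C(OC)OC
A4 | alternative 2 | methyl 2-[2-(dimethoxymethyl)-4,6-dihydroxyphenoxy]-4-methyl-6-(3-methylbut-2-enyloxy)benzoate | COC(=O)c1c(OCC=C(C)C)cc(C)cc1Oc1c(C(OC)OC)cc(O)cc1O
A5 | alternative 2 | methyl 2-(7,7-dimethoxy-2,4,6-trioxoheptyloxy)-4-methyl-6-(3-methylbut-2-enyloxy)benzoate | COC(=O)c1c(OCC=C(C)C)cc(C)cc1OCC(=O)CC(=O)CC(=O)C(OC)OC
A6 | alternative 3 | methyl 2-{2-[(methoxycarbonyloxy)methyl]-4,6-dimethoxyphenoxy}-4-methyl-6-(3-methylbut-2-enyloxy)benzoate | COC(=O)c1c(OCC=C(C)C)cc(C)cc1Oc1c(COC(=O)OC)cc(OC)cc1OC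
A7 | alternative 3 | 5-methyl-3-(3-methylbut-2-enyloxy)-2-(trimethylsilyl)phenyl trifluoromethanesulfonate | CC(C)=CCOc1cc(C)cc(OS(=O)(=O)C(F)(F)F)c1[Si](C)(C)C
A8 | alternative 3 | 2-[(methoxycarbonyloxy)methyl]-4,6-dimethoxyphenyl methyl carbonate | COC(=O)OCc1cc(OC)cc(OC)c1OC(=O)OC
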